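The cedar run at 45 °C shows more target at its last reading, 56.1%, than the oak run at 60 °C shows on its flat stretch, 45.5%, from the same charge.

| flask | starting material | reagent | temperature | remark | time |
|---|---|---|---|---|---|
| oak | 2 M | 3 M | 60 °C | the very flask that is asked about, followed so far |  |
| cedar | 2 M | 3 M | 45 °C | run made earlier |  |
| flask | 2.0 M | 3.00 M | 60 °C |  | 6.0 h |

- oak (time / h: target / %): 0.417: 28.1; 1.33: 42.3; 2.00: 44.7; 3.00: 45.5; 5.00: 45.4
- cedar (time / h: target / %): 0.833: 23.3; 3.00: 43.5; 4.00: 48.5; 6.00: 52.7; 10.0: 56.1

(standard deviation of a reading: 0.3 percentage points)

- north-east: at 6.0 h raise the temperature by 25 K, then wait 2.0 h
- north: at 6.0 h take out 90% of the target then present, then wait 2.0 h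
- west: change nothing and wait 2.0 h more

- what is taken out of target is counted as made
- reactions considered so far: 2 reagent -> self-condensation product; starting material + reagent -> target; target <-> isomer of the product

1. target, in percent of the starting material first charged, at 6.0 h
2. the option that brings most further target ("none" if no option brings more than 2 percentage points) (north-east / north / west / none)
3. target present, with what was taken out counted in, in percent of the starting material first charged, after north-east
4. target present, with what was taken out counted in, in percent of the starting material first charged, after west

1. The bench rule says that the species charged in deficit is the limiting reagent. Here c(reagent)/c(starting material) is 1.50, so by that rule starting material limits, and target should climb towards the whole charge.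

2. A ratio marks where the rule stops. If the charged reagent has finished reacting there, the flat oak reading costs 3.30 of charged reagent per target standing, more than the 1.50 charged per starting material. At that price the reagent charged in the oak flask pays for less than the whole charge of starting material.

3. Self-condensation goes with c(reagent) squared and the making with c(reagent) times c(starting material). I therefore take the reagent wasted per target standing as proportional to the charged c(reagent)/c(starting material). The constant of proportion, which I take as fixed at one temperature, is the waste number w. Supposing the charged reagent has finished reacting on the flat stretch, the balance gives target fraction y = 1/(w + c(starting material)/c(reagent)). The oak reading gives the waste number 1.53, and target lost to isomer counts in it as waste. The cedar run, still climbing, reads 1.12, which is less.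

4. My own reckoning is that this flask holds about 45.5% at 6.0 h and stays there under west, with starting material remaining. From readings of target by themselves I cannot tell which way heat moves target and isomer, so I give no number for north-east and do not commit on the best option.

5. The forecast gives 45.4% now, 45.4% after west, 27.5% after north-east, and north as best, on the ground that “the starting material is essentially consumed, and target and isomer have equilibrated”. Where I read the flat stretch as finished reagent, it reads equilibrium.

The flask gives 44.3% now, 43.1% after west and 55.8% after north-east. The best option is north-east, with a gain of 11 percentage points, against 4.4 points for north and −1.2 points for west.

    2 reagent → self-condensation product (k = 0.00797 M⁻¹ min⁻¹, Ea = 93.0 kJ mol⁻¹)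
    starting material + reagent → target (k = 0.00785 M⁻¹ min⁻¹, Ea = 71.0 kJ mol⁻¹)
    target ⇌ isomer of the product (K = 0.453, k = 0.00155 min⁻¹, Ea = 121 kJ mol⁻¹, ΔH = −75.0 kJ mol⁻¹)
    (constants at 60 °C)

At the start of this flask the making uses reagent at 0.33 of the rate of self-condensation. At 6.00 h, with reagent at 0.99% of its charge and starting material at 42%, the half-life of starting material by the making is 49 h, against 7.5 h for target by its forward step to isomer. The neighbour flask with 1.2 M of reagent, for which the waste number gives 31.3%, holds 28.1% of target.

The data were generated by integration from invented constants, and the scatter is random.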